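**Retrosynthetic overview**
- The target is reached from its 5-O-methyl ether (5,7,2',4',5'-pentamethoxy-6-prenylisoflavone) by chelation-controlled cleavage of the methyl ether peri to the C4 carbonyl.
- That pentamethyl ether is cut at O1–C8a and C4–C4a into a ring A aryne (3,5-dimethoxy-4-prenylbenzyne, released from an ortho-silylaryl triflate) and the enol of methyl α-formyl-(2,4,5-trimethoxyphenyl)acetate, which supplies O1, C2, C3, C4 and ring B. The pyranone (ring C) is the only ring formed; rings A and B are bought as arenes.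
- Feature used: on ring A, O1 and the C4 carbonyl sit on the adjacent carbons C8a and C4a, and C4a is flanked by the C5 oxygen. This is the pattern a 3-alkoxyaryne delivers when an oxygen nucleophile adds at the remote aryne carbon (C8a) and the anion left at C4a is acylated.
- The silylaryl triflate comes from 1,3-dimethoxybenzene by C2 prenylation, C5 borylation and oxidation to the symmetric phenol, carbamate-directed ortho-silylation and triflation. The enol comes from 2,4,5-trimethoxyphenylacetic acid by esterification and formylation with methyl formate.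

Key step: step 9

Assumption: the enol partner is written as its hydrogen-bonded Z form; any E enol or aldehyde tautomer that accompanies it should give the same enolate under the conditions of the key step, and 2,4,5-trimethoxyphenylacetic acid is taken as purchasable.

**Route**

Step 1
Reactants: 1 1,3-dimethoxybenzene; 2 prenyl bromide (1-bromo-3-methylbut-2-ene)
Product: 4 1,3-dimethoxy-2-(3-methylbut-2-en-1-yl)benzene, via 2,6-dimethoxyphenyllithium 3 (not isolated)
Conditions: n-BuLi, THF, 0 °C to rt; then 2, CuI (10 mol %), −78 °C to rt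
Reagents that add atoms: none
Why: Directed ortho-metalation should occur at C2 between the two methoxy groups, and the aryllithium should then be allylated at the unhindered primary carbon of prenyl bromide (copper-assisted SN2 allylation).

Step 2
Reactants: 4 1,3-dimethoxy-2-(3-methylbut-2-en-1-yl)benzene
Product: 5 2-[3,5-dimethoxy-4-(3-methylbut-2-en-1-yl)phenyl]-4,4,5,5-tetramethyl-1,3,2-dioxaborolane
Conditions: [Ir(OMe)(cod)]2 (1.5 mol %), 4,4'-di-tert-butyl-2,2'-bipyridine (3 mol %), B2pin2, THF, 80 °C
Reagents that add atoms: bis(pinacolato)diboron, CC1(C)OB(OC1(C)C)B1OC(C)(C)C(C)(C)O1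
Why: Iridium-catalysed aromatic C–H borylation is governed by sterics, and C5 is the only ring C–H without an ortho substituent, while the trisubstituted prenyl alkene is expected to react far more slowly than this open arene position.

Step 3
Reactants: 5 2-[3,5-dimethoxy-4-(3-methylbut-2-en-1-yl)phenyl]-4,4,5,5-tetramethyl-1,3,2-dioxaborolane
Product: 6 3,5-dimethoxy-4-(3-methylbut-2-en-1-yl)phenol
Conditions: 30% aq H2O2, NaOH, THF, 0 °C to rt
Reagents that add atoms: hydrogen peroxide, OO
Why: Oxidation of an aryl boronate with alkaline hydrogen peroxide (hydroperoxide adds to boron, the aryl group migrates from boron to oxygen) should give the phenol, and nucleophilic peroxide does not epoxidise an isolated electron-rich alkene.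

Step 4
Reactants: 6 3,5-dimethoxy-4-(3-methylbut-2-en-1-yl)phenol
Product: 7 3,5-dimethoxy-4-(3-methylbut-2-en-1-yl)phenyl N-(propan-2-yl)carbamate
Conditions: i-PrNCO, Et3N (cat.), CH2Cl2, rt
Reagents that add atoms: isopropyl isocyanate, CC(C)N=C=O
Why: Base-catalysed addition of a phenol to an isocyanate (carbamoylation) is a clean, atom-economic way to install the directing group needed for the next step.

Step 5
Reactants: 7 3,5-dimethoxy-4-(3-methylbut-2-en-1-yl)phenyl N-(propan-2-yl)carbamate
Product: 11 3,5-dimethoxy-4-(3-methylbut-2-en-1-yl)-2-(trimethylsilyl)phenyl N-(propan-2-yl)carbamate, via N-silyl carbamate 8 (not isolated), via ortho-lithiated N-silyl carbamate 9 (not isolated), via N-silyl C-silyl carbamate 10 (not isolated)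
Conditions: TBSOTf, TMEDA, Et2O, 0 °C to rt; n-BuLi, TMEDA, −78 °C; TMSCl, −78 °C to rt; aq NaHSO4 work-up
Reagents that add atoms: chlorotrimethylsilane, C[Si](C)(C)Cl
Why: Transient N-silylation masks the carbamate N–H, the carbamate then directs ortho-lithiation (directed ortho-metalation) to the equivalent C2/C6 positions that are also flanked by a methoxy group, TMSCl traps the aryllithium, and the N–Si bond is hydrolysed on acidic work-up while the C–Si bond stays.

Step 6
Reactants: 11 3,5-dimethoxy-4-(3-methylbut-2-en-1-yl)-2-(trimethylsilyl)phenyl N-(propan-2-yl)carbamate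
Product: 13 3,5-dimethoxy-4-(3-methylbut-2-en-1-yl)-2-(trimethylsilyl)phenyl trifluoromethanesulfonate, via silyl phenol 12 (not isolated)
Conditions: DBU, Et2NH, MeCN, 40 °C; then PhNTf2, rt
Reagents that add atoms: N-phenylbis(trifluoromethanesulfonimide), O=S(=O)(N(c1ccccc1)S(=O)(=O)C(F)(F)F)C(F)(F)F
Why: DBU should induce E1cB fragmentation of the N-monosubstituted carbamate to the phenoxide and isopropyl isocyanate, which Et2NH scavenges, and the phenoxide is then O-triflated by PhNTf2 under conditions that leave the aryl–silicon bond and the alkene alone.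

Step 7
Reactants: 14 2-(2,4,5-trimethoxyphenyl)acetic acid
Product: 15 methyl 2-(2,4,5-trimethoxyphenyl)acetate
Conditions: MeOH, H2SO4 (cat.), reflux
Reagents that add atoms: methanol, CO
Why: Fischer esterification of an unhindered arylacetic acid in excess methanol should go to completion.

Step 8
Reactants: 15 methyl 2-(2,4,5-trimethoxyphenyl)acetate; 16 methyl formate
Product: 17 methyl (Z)-3-hydroxy-2-(2,4,5-trimethoxyphenyl)prop-2-enoate
Conditions: NaH, THF, 0 °C to rt; then 1 M HCl
Reagents that add atoms: none
Why: Crossed Claisen condensation of the ester enolate with non-enolisable methyl formate is driven by formation of the stabilised sodium enolate of the product, which on acidification should give the hydrogen-bonded Z enol.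

Step 9
Reactants: 13 3,5-dimethoxy-4-(3-methylbut-2-en-1-yl)-2-(trimethylsilyl)phenyl trifluoromethanesulfonate; 17 methyl (Z)-3-hydroxy-2-(2,4,5-trimethoxyphenyl)prop-2-enoate
Product: 19 5,7-dimethoxy-6-(3-methylbut-2-en-1-yl)-3-(2,4,5-trimethoxyphenyl)-4H-chromen-4-one, via aryne 18 (not isolated)
Conditions: CsF (4 equiv), THF, 65 °C; 17 in 1.5-fold excess
Reagents that add atoms: none
Why: Proposed new method: fluoride attacks silicon in 13 and triflate leaves to give aryne 18, while CsF also converts 17 into its caesium enolate, whose aldehyde-derived oxygen adds to the aryne carbon remote from the C5 methoxy group (O1–C8a), so that the aryl anion lands on C4a, adds to the ester carbonyl held cis on the Z enol ether and expels methoxide (C4–C4a). The closest known reaction type is the CsF-mediated tandem O-arylation and intramolecular acyl capture of arynes by salicylate esters that gives xanthones, transferred here from a phenoxide to an acyclic formyl-ester enolate. The pyranone (ring C) closes by 6-exo-trig addition of the aryl anion to the ester followed by elimination, the anion sitting five atoms from the carbonyl carbon. No stereocenter is formed. Three selectivities are needed: the regiochemistry of addition to the aryne, secured by the inductive and distortion effect of the flanking C5 methoxy group and by the lower hindrance at C8a; O- over C-arylation of the ambident enolate, favoured because the alpha carbon is fully substituted and shielded by the ortho-methoxyaryl group while the aldehyde-derived oxygen is exposed; and the Z geometry of the enol ether, for which THF is chosen so that the caesium enolate reacts as a chelated contact ion pair with both oxygens on the same side. Acyl capture should outrun protonation of the aryl anion because it is intramolecular and the medium is aprotic.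

Step 10
Reactants: 19 5,7-dimethoxy-6-(3-methylbut-2-en-1-yl)-3-(2,4,5-trimethoxyphenyl)-4H-chromen-4-one
Product: 20 5-hydroxy-7-methoxy-6-(3-methylbut-2-en-1-yl)-3-(2,4,5-trimethoxyphenyl)-4H-chromen-4-one
Conditions: MgI2·OEt2 (3 equiv), THF, 50 °C; then cold 0.5 M HCl
Reagents that add atoms: none
Why: Chelation-assisted Lewis-acid ether cleavage should be selective because magnesium bridges the C4 carbonyl and the C5 oxygen in a six-membered chelate and iodide then removes that methyl group by SN2, while the other four methoxy groups have no such chelate and the absence of strong Brønsted acid protects the prenyl group from cyclisation onto the new phenol.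

**Compound list**

1 | 1,3-dimethoxybenzene | COc1cccc(OC)c1 | starting material
2 | prenyl bromide (1-bromo-3-methylbut-2-ene) | CC(C)=CCBr | starting material
3 | 2,6-dimethoxyphenyllithium | [Li]c1c(OC)cccc1OC | intermediate (not isolated)
4 | 1,3-dimethoxy-2-(3-methylbut-2-en-1-yl)benzene | COc1cccc(OC)c1CC=C(C)C | intermediate
5 | 2-[3,5-dimethoxy-4-(3-methylbut-2-en-1-yl)phenyl]-4,4,5,5-tetramethyl-1,3,2-dioxaborolane | COc1cc(B2OC(C)(C)C(C)(C)O2)cc(OC)c1CC=C(C)C | intermediate
6 | 3,5-dimethoxy-4-(3-methylbut-2-en-1-yl)phenol | COc1cc(O)cc(OC)c1CC=C(C)C | intermediate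
7 | 3,5-dimethoxy-4-(3-methylbut-2-en-1-yl)phenyl N-(propan-2-yl)carbamate | CC(C)NC(=O)Oc1cc(OC)c(CC=C(C)C)c(OC)c1 | intermediate
8 | 3,5-dimethoxy-4-(3-methylbut-2-en-1-yl)phenyl N-(tert-butyldimethylsilyl)-N-(propan-2-yl)carbamate | CC(C)N(C(=O)Oc1cc(OC)c(CC=C(C)C)c(OC)c1)[Si](C)(C)C(C)(C)C | intermediate (not isolated)
9 | 2-lithio-3,5-dimethoxy-4-(3-methylbut-2-en-1-yl)phenyl N-(tert-butyldimethylsilyl)-N-(propan-2-yl)carbamate | CC(C)N(C(=O)Oc1cc(OC)c(CC=C(C)C)c(OC)c1[Li])[Si](C)(C)C(C)(C)C | intermediate (not isolated)
10 | 3,5-dimethoxy-4-(3-methylbut-2-en-1-yl)-2-(trimethylsilyl)phenyl N-(tert-butyldimethylsilyl)-N-(propan-2-yl)carbamate | CC(C)N(C(=O)Oc1cc(OC)c(CC=C(C)C)c(OC)c1[Si](C)(C)C)[Si](C)(C)C(C)(C)C | intermediate (not isolated)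
11 | 3,5-dimethoxy-4-(3-methylbut-2-en-1-yl)-2-(trimethylsilyl)phenyl N-(propan-2-yl)carbamate | CC(C)NC(=O)Oc1cc(OC)c(CC=C(C)C)c(OC)c1[Si](C)(C)C | intermediate
12 | 3,5-dimethoxy-4-(3-methylbut-2-en-1-yl)-2-(trimethylsilyl)phenol (formed as its DBU salt) | COc1cc(O)c([Si](C)(C)C)c(OC)c1CC=C(C)C | intermediate (not isolated)
13 | 3,5-dimethoxy-4-(3-methylbut-2-en-1-yl)-2-(trimethylsilyl)phenyl trifluoromethanesulfonate | COc1cc(OS(=O)(=O)C(F)(F)F)c([Si](C)(C)C)c(OC)c1CC=C(C)C | intermediate
14 | 2-(2,4,5-trimethoxyphenyl)acetic acid | COc1cc(OC)c(CC(=O)O)cc1OC | starting material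
15 | methyl 2-(2,4,5-trimethoxyphenyl)acetate | COC(=O)Cc1cc(OC)c(OC)cc1OC | intermediate
16 | methyl formate | COC=O | starting material
17 | methyl (Z)-3-hydroxy-2-(2,4,5-trimethoxyphenyl)prop-2-enoate | O/C=C(\C(=O)OC)c1cc(OC)c(OC)cc1OC | intermediate
18 | 1,2-didehydro-3,5-dimethoxy-4-(3-methylbut-2-en-1-yl)benzene (aryne) | COC1=CC#CC(OC)=C1CC=C(C)C | intermediate (not isolated)
19 | 5,7-dimethoxy-6-(3-methylbut-2-en-1-yl)-3-(2,4,5-trimethoxyphenyl)-4H-chromen-4-one | COc1cc(OC)c(-c2coc3cc(OC)c(CC=C(C)C)c(OC)c3c2=O)cc1OC | intermediate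
20 | 5-hydroxy-7-methoxy-6-(3-methylbut-2-en-1-yl)-3-(2,4,5-trimethoxyphenyl)-4H-chromen-4-one | COc1cc(OC)c(-c2coc3cc(OC)c(CC=C(C)C)c(O)c3c2=O)cc1OC | target

**Step count**

Total step count: 10 (steps 1–6 to the aryne precursor, steps 7–8 to the enol, steps 9–10 to the target).
Longest linear sequence: 8 steps (1, 2, 3, 4, 5, 6, 9, 10).

**Steps most likely to fail**

1. Step 9 (aryne annulation). The ambident enolate may attack the aryne through carbon, which would lead to C-arylated or insertion products. It may also react through its E form, so that the aryl anion cannot reach the ester and is protonated to an open aryl vinyl ether. Released methoxide may consume aryne. Fallback by known chemistry (deoxybenzoin route), setting out from carbamate 7 and acid 14 and coming back at 19: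
   - Acid 14 is converted with 1,1'-carbonyldiimidazole and N,O-dimethylhydroxylamine hydrochloride in CH2Cl2 into N-methoxy-N-methyl-2-(2,4,5-trimethoxyphenyl)acetamide F1.
   - Carbamate 7 is N-silylated and ortho-lithiated as in step 5 (compounds 8 and 9), and 9 is acylated with F1 at −78 °C to give 3,5-dimethoxy-4-(3-methylbut-2-en-1-yl)-2-[(2,4,5-trimethoxyphenyl)acetyl]phenyl N-(tert-butyldimethylsilyl)-N-(propan-2-yl)carbamate F2, which is not isolated.
   - Aqueous NaHSO4 work-up removes the N-silyl group and should give 3,5-dimethoxy-4-(3-methylbut-2-en-1-yl)-2-[(2,4,5-trimethoxyphenyl)acetyl]phenyl N-(propan-2-yl)carbamate F3.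
   - DBU and Et2NH in MeCN at 40 °C cleave the carbamate to the 2-hydroxydeoxybenzoin 1-[6-hydroxy-2,4-dimethoxy-3-(3-methylbut-2-en-1-yl)phenyl]-2-(2,4,5-trimethoxyphenyl)ethan-1-one F4.
   - Heating F4 with N,N-dimethylformamide dimethyl acetal in toluene at 100 °C should add C2 as an enaminone that cyclises onto the phenol with loss of dimethylamine, giving 19.

2. Step 2 (C–H borylation beside a prenyl group). Iridium hydride and boryl species may hydroborate or isomerise the prenyl double bond, or the alkene may slow the catalyst so that conversion stalls. Fallback, setting out from 1 and coming back at 6, in which the alkene is introduced only after the iridium step: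
   - 1 is borylated under the conditions of step 2 to 2-(3,5-dimethoxyphenyl)-4,4,5,5-tetramethyl-1,3,2-dioxaborolane F5 and oxidised with alkaline H2O2 to 3,5-dimethoxyphenol F6.
   - F6 is silylated with TIPSCl and imidazole in DMF to (3,5-dimethoxyphenoxy)tri(propan-2-yl)silane F7.
   - n-BuLi in THF at 0 °C should metalate F7 between the two methoxy groups, since the bulky silyl ether neither directs nor leaves its ortho positions accessible, giving [2,6-dimethoxy-4-(tri(propan-2-yl)silyloxy)phenyl]lithium F8, which is not isolated.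
   - F8 is allylated with 2 and catalytic CuI to [3,5-dimethoxy-4-(3-methylbut-2-en-1-yl)phenoxy]tri(propan-2-yl)silane F9.
   - Bu4NF in THF at 0 °C removes the silyl group to give 6.

3. Step 5 (directed ortho-silylation). Lateral deprotonation of the benzylic and allylic CH2 flanked by two methoxy groups, or anionic ortho-Fries migration of the carbamoyl group on warming, may compete with ring lithiation and C-silylation. Fallback (retro-Brook route), setting out from 6 and coming back at 13:
   - Phenol 6 is monobrominated ortho to the hydroxyl with NBS in CH2Cl2 at −78 °C, where the highly activated ring should react before the alkene, to give 2-bromo-3,5-dimethoxy-4-(3-methylbut-2-en-1-yl)phenol F10.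
   - F10 is O-silylated with hexamethyldisilazane in refluxing THF to [2-bromo-3,5-dimethoxy-4-(3-methylbut-2-en-1-yl)phenoxy]trimethylsilane F11.
   - n-BuLi in THF at −100 to −78 °C effects bromine–lithium exchange with 1,3 oxygen-to-carbon silyl migration (retro-Brook rearrangement) to the lithium salt of 12.
   - Tf2O at −78 °C triflates that phenoxide to give 13.

**Further compounds**

F1 | step 9 | N-methoxy-N-methyl-2-(2,4,5-trimethoxyphenyl)acetamide | CON(C)C(=O)Cc1cc(OC)c(OC)cc1OC
F2 | step 9 | 3,5-dimethoxy-4-(3-methylbut-2-en-1-yl)-2-[(2,4,5-trimethoxyphenyl)acetyl]phenyl N-(tert-butyldimethylsilyl)-N-(propan-2-yl)carbamate | CC(C)N(C(=O)Oc1cc(OC)c(CC=C(C)C)c(OC)c1C(=O)Cc1cc(OC)c(OC)cc1OC)[Si](C)(C)C(C)(C)C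
F3 | step 9 | 3,5-dimethoxy-4-(3-methylbut-2-en-1-yl)-2-[(2,4,5-trimethoxyphenyl)acetyl]phenyl N-(propan-2-yl)carbamate | CC(C)NC(=O)Oc1cc(OC)c(CC=C(C)C)c(OC)c1C(=O)Cc1cc(OC)c(OC)cc1OC
F4 | step 9 | 1-[6-hydroxy-2,4-dimethoxy-3-(3-methylbut-2-en-1-yl)phenyl]-2-(2,4,5-trimethoxyphenyl)ethan-1-one | COc1cc(O)c(C(=O)Cc2cc(OC)c(OC)cc2OC)c(OC)c1CC=C(C)C
F5 | step 2 | 2-(3,5-dimethoxyphenyl)-4,4,5,5-tetramethyl-1,3,2-dioxaborolane | COc1cc(OC)cc(B2OC(C)(C)C(C)(C)O2)c1
F6 | step 2 | 3,5-dimethoxyphenol | COc1cc(O)cc(OC)c1
F7 | step 2 | (3,5-dimethoxyphenoxy)tri(propan-2-yl)silane | COc1cc(OC)cc(O[Si](C(C)C)(C(C)C)C(C)C)c1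
F8 | step 2 | [2,6-dimethoxy-4-(tri(propan-2-yl)silyloxy)phenyl]lithium | [Li]c1c(OC)cc(O[Si](C(C)C)(C(C)C)C(C)C)cc1OC
F9 | step 2 | [3,5-dimethoxy-4-(3-methylbut-2-en-1-yl)phenoxy]tri(propan-2-yl)silane | COc1cc(O[Si](C(C)C)(C(C)C)C(C)C)cc(OC)c1CC=C(C)C
F10 | step 5 | 2-bromo-3,5-dimethoxy-4-(3-methylbut-2-en-1-yl)phenol | COc1cc(O)c(Br)c(OC)c1CC=C(C)C
F11 | step 5 | [2-bromo-3,5-dimethoxy-4-(3-methylbut-2-en-1-yl)phenoxy]trimethylsilane | COc1cc(O[Si](C)(C)C)c(Br)c(OC)c1CC=C(C)C
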